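By 2.00 min the target in Sunday's run stands level, so once the charge is converted, time drops out and you need to know how the converted charge was split.

| flask | starting material | target | remark | time |
|---|---|---|---|---|
| Sunday's | 20 mM | 0.59 mM | run made earlier |  |
| Tuesday's | 20 mM | 1.3 mM | run made earlier |  |
| Friday's | 16 mM | 1 mM | run made earlier |  |
| blue | 20 mM | 1.00 mM |  | 12 min |
| red | 10 mM | 0.500 mM |  | 12 min |

| run | time / min | target / % | side product / % |
|---|---|---|---|
| Sunday's | 0.833 | 47.9 | 7.1 |
| Sunday's | 2.00 | 91.6 | 10.5 |
| Sunday's | 4.00 | 92.0 | 11.0 |
| Sunday's | 6.00 | 92.3 | 11.9 |
| Sunday's | 8.00 | 92.0 | 10.0 |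
| Tuesday's | 1.50 | 93.5 | 12.7 |
| Tuesday's | 3.00 | 96.6 | 13.6 |
| Tuesday's | 5.00 | 96.0 | 12.0 |
| Tuesday's | 6.00 | 95.1 | 12.4 |
| Tuesday's | 8.00 | 94.1 | 11.1 |
| Friday's | 1.50 | 88.4 | 10.5 |
| Friday's | 3.00 | 94.3 | 13.4 |
| Friday's | 5.00 | 95.4 | 12.1 |
| Friday's | 6.00 | 96.4 | 12.2 |
| Friday's | 8.00 | 93.3 | 11.4 |

(scatter of a reading: 1 percentage point)

- percentages count the starting material that a species holds: one side product counts as two

- which of the two ends with the higher share of target in all that became target or side product ("neither" if they lie within 2 percentage points) (blue / red / neither)
- share of target in all that became target or side product, blue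
- share of target in all that became target or side product, red

Work in fractions of the charge. Take the seed of target off the readings and the balance closes: at 4.00 min, Sunday's new target plus side product comes to 100%. So call the side cut the fraction of the converted charge that stands as side product, the complement of the selectivity. Replace its curve by its mean over the 12 level readings, and you get 11.8%, good to about 0.29 percentage points.

The seed counts as target in the asked share, so the share is one minus the side cut divided by one plus the seed fraction. Ignore the seed and you have the low extreme, 88.2%. Tuesday's seed, the richest of the runs, gives the high one, 88.9%. Blue and red both carry a seed fraction of 5.00%, below Tuesday's 6.50%, and the same reckoning gives them 88.8%. If red's clock stretches with dilution, Sunday's level time becomes 4.00 min, shorter than 12 min. Red's 10 mM lies below the runs, though, so holding the side cut there is an assumption.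

The forecast gave 88.5% for blue and 88.5% for red, hence neither, reasoning that “target and side product appear to have the same concentration dependence”.

The flask gives 89.0% for blue and 89.0% for red, so the answer is neither.

    starting material + target → 2 target (k = 3.60 L mol⁻¹ s⁻¹)
    starting material → target (k = 9.30 × 10⁻⁶ s⁻¹)
    starting material + target → side product (k = 0.220 L mol⁻¹ s⁻¹)

Left until 120 min, blue still reads 89.0%. The share of 88.8% reckoned from the side cut of 11.8% lies 0.20 points from that result.

Now take blue with 8.0 mM of starting material, which raises the seed fraction to 12.5%. The side cut then gives 89.5%, and the computed flask gives 89.8%.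

(The data come from a simulation for substances that don't exist; scatter was added.)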